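## Retrosynthetic overview

- The quinone is the only ring and is made last: thermal 4π-electrocyclic ring opening of a 4-alkynyl-4-hydroxycyclobutenone, then ring closure of the enynylketene (Moore rearrangement), puts the side chain next to the C=O flanked by C–OMe.
- The cyclobutenone comes from dimethyl squarate: addition of a lithium enynide, then MeLi addition and (CF3CO)2O-induced carbonyl transposition fix the OMe/Me pattern; the tiglate goes on just before the thermolysis.
- The C(=CH2)–C≡C unit comes from methylenation of an α-silyloxy ynone, made from an α-silyloxy ester and LiC≡CSiMe3.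
- The ester carries the only stereocentre and comes from methyl (S)-glycidate opened at CH2 by Me2C=CHMgBr; no bond to that centre is broken afterwards.

Assumption: the target stereocentre is (S) as read from the SMILES; ring C4 of every cyclobutenone intermediate (and the methyl carbinol carbon of the MeLi adduct) forms as a mixture of epimers and is written without configuration, because it becomes a quinone carbonyl carbon in the last step.

## Route

Step 1
Reactants: 1 methyl (2S)-oxirane-2-carboxylate; 2 (2-methylprop-1-en-1-yl)magnesium bromide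
Product: 3 methyl (2S)-2-hydroxy-5-methylhex-4-enoate
Conditions: 2 (1.3 equiv), CuBr·SMe2 (10 mol%), THF, −78 → −40 °C; aq. NH4Cl
Reagents that add atoms: (2-methylprop-1-en-1-yl)magnesium bromide (2), CC(C)=C[Mg]Br
Why: CuBr·SMe2-catalysed SN2 epoxide opening by the alkenylmagnesium bromide occurs at the unsubstituted CH2 faster than attack on the ester at low temperature, and since the C2–O bond is untouched the bought (S) centre is retained.

Step 2
Reactants: 3 methyl (2S)-2-hydroxy-5-methylhex-4-enoate; 4 chlorotriethylsilane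
Product: 5 methyl (2S)-5-methyl-2-[(triethylsilyl)oxy]hex-4-enoate
Conditions: 4 (1.2 equiv), imidazole, CH2Cl2, 0 °C → rt
Reagents that add atoms: chlorotriethylsilane (4), CC[Si](Cl)(CC)CC
Why: Silyl ether formation masks the hydroxyl against the organolithium steps, and the triethylsilyl group can later be removed together with the ring trimethylsilyl ether under mild buffered fluoride conditions.

Step 3
Reactants: 5 methyl (2S)-5-methyl-2-[(triethylsilyl)oxy]hex-4-enoate; 6 ethynyltrimethylsilane
Product: 8 (4S)-7-methyl-4-[(triethylsilyl)oxy]-1-(trimethylsilyl)oct-6-en-1-yn-3-one, via lithium (trimethylsilyl)acetylide 7 (not isolated)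
Conditions: 6, n-BuLi, THF, −78 °C; BF3·OEt2, −78 °C; then 5, −78 °C; aq. NH4Cl
Reagents that add atoms: ethynyltrimethylsilane (6), C#C[Si](C)(C)C
Why: Yamaguchi-type acylation, in which the weakly basic alkynyl–BF3 species adds once to the ester and gives the ynone without enolising the α-silyloxy centre at −78 °C.

Step 4
Reactants: 8 (4S)-7-methyl-4-[(triethylsilyl)oxy]-1-(trimethylsilyl)oct-6-en-1-yn-3-one; 9 dibromomethane
Product: 11 triethyl{[(3S)-6-methyl-2-[(trimethylsilyl)ethynyl]hepta-1,5-dien-3-yl]oxy}silane, via bis(bromozincio)methane 10 (not isolated)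
Conditions: Zn, 9, TiCl4, THF, −40 → 5 °C (reagent pre-formed); then 8, CH2Cl2, 0 °C → rt
Reagents that add atoms: dibromomethane (9), BrCBr
Why: Takai–Lombardo methylenation with the non-basic CH2(ZnBr)2/TiCl4 reagent converts the ketone into the 1,1-disubstituted alkene without epimerising the adjacent stereocentre or touching the alkyne.

Step 5
Reactants: 11 triethyl{[(3S)-6-methyl-2-[(trimethylsilyl)ethynyl]hepta-1,5-dien-3-yl]oxy}silane; 12 methyllithium; 13 3,4-dimethoxycyclobut-3-ene-1,2-dione; 14 chlorotrimethylsilane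
Product: 17 2,3-dimethoxy-4-{(4S)-7-methyl-3-methylidene-4-[(triethylsilyl)oxy]oct-6-en-1-yn-1-yl}-4-[(trimethylsilyl)oxy]cyclobut-2-en-1-one, via lithium enynide 15 (not isolated), via lithium cyclobutenolate 16 (not isolated)
Conditions: 12 (as MeLi·LiBr, 1.05 equiv), THF, 0 °C → rt, 2 h; then added to 13, THF, −78 °C; 14 (1.5 equiv), −78 → 0 °C
Reagents that add atoms: 3,4-dimethoxycyclobut-3-ene-1,2-dione (13), COC1=C(OC)C(=O)C1=O; chlorotrimethylsilane (14), C[Si](C)(C)Cl
Why: MeLi cleaves the C(sp)–Si bond to the lithium acetylide, which undergoes 1,2-addition to one carbonyl of the symmetrical squarate, and in situ O-silylation gives the protected adduct as both ring-C4 epimers, which does not matter because this carbon becomes a carbonyl later.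

Step 6
Reactants: 17 2,3-dimethoxy-4-{(4S)-7-methyl-3-methylidene-4-[(triethylsilyl)oxy]oct-6-en-1-yn-1-yl}-4-[(trimethylsilyl)oxy]cyclobut-2-en-1-one; 12 methyllithium; 18 water
Product: 20 2-methoxy-3-methyl-4-{(4S)-7-methyl-3-methylidene-4-[(triethylsilyl)oxy]oct-6-en-1-yn-1-yl}-4-[(trimethylsilyl)oxy]cyclobut-2-en-1-one, via lithium alkoxide 19 (not isolated)
Conditions: 12 (1.2 equiv), THF, −78 °C; (CF3CO)2O (1.5 equiv), −78 °C; aq. NaHCO3 (18), −78 → 0 °C
Reagents that add atoms: methyllithium (12), [Li]C; water (18), O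
Why: 1,2-addition of MeLi to the remaining carbonyl followed by trifluoroacetylation and ionisation of the new tertiary alkoxide (the silylated one cannot ionise) gives a methoxy-stabilised allyl cation that is hydrolysed at the distal methoxy carbon, a 1,3-carbonyl transposition that leaves OMe next to C=O and Me next to the carbinol carbon.

Step 7
Reactants: 20 2-methoxy-3-methyl-4-{(4S)-7-methyl-3-methylidene-4-[(triethylsilyl)oxy]oct-6-en-1-yn-1-yl}-4-[(trimethylsilyl)oxy]cyclobut-2-en-1-one
Product: 21 4-hydroxy-4-[(4S)-4-hydroxy-7-methyl-3-methylideneoct-6-en-1-yn-1-yl]-2-methoxy-3-methylcyclobut-2-en-1-one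
Conditions: HF·pyridine, pyridine, THF, 0 °C
Reagents that add atoms: none
Why: Buffered fluoride desilylation removes both the tertiary trimethylsilyl and the secondary triethylsilyl ether without the strong acid that would ionise the tertiary propargylic ring alcohol.

Step 8
Reactants: 21 4-hydroxy-4-[(4S)-4-hydroxy-7-methyl-3-methylideneoct-6-en-1-yn-1-yl]-2-methoxy-3-methylcyclobut-2-en-1-one; 22 (2E)-2-methylbut-2-enoyl chloride
Product: 23 (3S)-2-[(1-hydroxy-3-methoxy-2-methyl-4-oxocyclobut-2-en-1-yl)ethynyl]-6-methylhepta-1,5-dien-3-yl (2E)-2-methylbut-2-enoate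
Conditions: 22 (1.1 equiv), pyridine, DMAP (5 mol%), CH2Cl2, −20 → 0 °C
Reagents that add atoms: (2E)-2-methylbut-2-enoyl chloride (22), C/C=C(\C)C(Cl)=O
Why: Nucleophilic acyl substitution is much faster at the secondary allylic hydroxyl than at the hindered tertiary ring hydroxyl, it breaks no bond to the stereocentre, and the (E)-tiglate is the thermodynamically stable geometry.

Step 9
Reactants: 23 (3S)-2-[(1-hydroxy-3-methoxy-2-methyl-4-oxocyclobut-2-en-1-yl)ethynyl]-6-methylhepta-1,5-dien-3-yl (2E)-2-methylbut-2-enoate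
Product: 26 (3S)-2-(5-methoxy-4-methyl-3,6-dioxocyclohexa-1,4-dien-1-yl)-6-methylhepta-1,5-dien-3-yl (2E)-2-methylbut-2-enoate, via enynylketene 24 (not isolated), via phenoxyl aryl diradical 25 (not isolated)
Conditions: toluene (0.01 M, degassed), 110 °C, 1–2 h
Reagents that add atoms: none
Why: Moore rearrangement, in which conrotatory 4π-electrocyclic ring opening with the hydroxyl rotating outward places the alkynyl group cis to the ketene, ring closure of the ketene carbon onto the distal alkyne carbon forms the six-membered ring, and transfer of the hydroxyl hydrogen to the ring radical gives the quinone with the side chain next to the C=O flanked by C–OMe in a pure isomerisation.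

## Compound list

1 | methyl (2S)-oxirane-2-carboxylate (methyl (S)-glycidate) | COC(=O)[C@@H]1CO1 | starting material
2 | (2-methylprop-1-en-1-yl)magnesium bromide | CC(C)=C[Mg]Br | starting material
3 | methyl (2S)-2-hydroxy-5-methylhex-4-enoate | COC(=O)[C@@H](O)CC=C(C)C | intermediate
4 | chlorotriethylsilane | CC[Si](Cl)(CC)CC | starting material
5 | methyl (2S)-5-methyl-2-[(triethylsilyl)oxy]hex-4-enoate | COC(=O)[C@@H](O[Si](CC)(CC)CC)CC=C(C)C | intermediate
6 | ethynyltrimethylsilane | C#C[Si](C)(C)C | starting material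
7 | lithium (trimethylsilyl)acetylide | [Li]C#C[Si](C)(C)C | intermediate
8 | (4S)-7-methyl-4-[(triethylsilyl)oxy]-1-(trimethylsilyl)oct-6-en-1-yn-3-one | C[Si](C)(C)C#CC(=O)[C@@H](O[Si](CC)(CC)CC)CC=C(C)C | intermediate
9 | dibromomethane | BrCBr | starting material
10 | bis(bromozincio)methane | Br[Zn]C[Zn]Br | intermediate
11 | triethyl{[(3S)-6-methyl-2-[(trimethylsilyl)ethynyl]hepta-1,5-dien-3-yl]oxy}silane | C[Si](C)(C)C#CC(=C)[C@@H](O[Si](CC)(CC)CC)CC=C(C)C | intermediate
12 | methyllithium | [Li]C | starting material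
13 | 3,4-dimethoxycyclobut-3-ene-1,2-dione (dimethyl squarate) | COC1=C(OC)C(=O)C1=O | starting material
14 | chlorotrimethylsilane | C[Si](C)(C)Cl | starting material
15 | {(4S)-7-methyl-3-methylidene-4-[(triethylsilyl)oxy]oct-6-en-1-yn-1-yl}lithium (lithium enynide) | [Li]C#CC(=C)[C@@H](O[Si](CC)(CC)CC)CC=C(C)C | intermediate
16 | lithium 2,3-dimethoxy-1-{(4S)-7-methyl-3-methylidene-4-[(triethylsilyl)oxy]oct-6-en-1-yn-1-yl}-4-oxocyclobut-2-en-1-olate | [Li]OC1(C#CC(=C)[C@@H](O[Si](CC)(CC)CC)CC=C(C)C)C(OC)=C(OC)C1=O | intermediate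
17 | 2,3-dimethoxy-4-{(4S)-7-methyl-3-methylidene-4-[(triethylsilyl)oxy]oct-6-en-1-yn-1-yl}-4-[(trimethylsilyl)oxy]cyclobut-2-en-1-one | COC1=C(OC)C(O[Si](C)(C)C)(C#CC(=C)[C@@H](O[Si](CC)(CC)CC)CC=C(C)C)C1=O | intermediate
18 | water | O | starting material
19 | lithium 2,3-dimethoxy-1-methyl-4-{(4S)-7-methyl-3-methylidene-4-[(triethylsilyl)oxy]oct-6-en-1-yn-1-yl}-4-[(trimethylsilyl)oxy]cyclobut-2-en-1-olate | [Li]OC1(C)C(OC)=C(OC)C1(O[Si](C)(C)C)C#CC(=C)[C@@H](O[Si](CC)(CC)CC)CC=C(C)C | intermediate
20 | 2-methoxy-3-methyl-4-{(4S)-7-methyl-3-methylidene-4-[(triethylsilyl)oxy]oct-6-en-1-yn-1-yl}-4-[(trimethylsilyl)oxy]cyclobut-2-en-1-one | COC1=C(C)C(O[Si](C)(C)C)(C#CC(=C)[C@@H](O[Si](CC)(CC)CC)CC=C(C)C)C1=O | intermediate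
21 | 4-hydroxy-4-[(4S)-4-hydroxy-7-methyl-3-methylideneoct-6-en-1-yn-1-yl]-2-methoxy-3-methylcyclobut-2-en-1-one | COC1=C(C)C(O)(C#CC(=C)[C@@H](O)CC=C(C)C)C1=O | intermediate
22 | (2E)-2-methylbut-2-enoyl chloride (tigloyl chloride) | C/C=C(\C)C(Cl)=O | starting material
23 | (3S)-2-[(1-hydroxy-3-methoxy-2-methyl-4-oxocyclobut-2-en-1-yl)ethynyl]-6-methylhepta-1,5-dien-3-yl (2E)-2-methylbut-2-enoate | COC1=C(C)C(O)(C#CC(=C)[C@H](CC=C(C)C)OC(=O)/C(C)=C/C)C1=O | intermediate
24 | (3S)-2-[(3E)-3-hydroxy-5-methoxy-4-methyl-6-oxohexa-3,5-dien-1-yn-1-yl]-6-methylhepta-1,5-dien-3-yl (2E)-2-methylbut-2-enoate (enynylketene) | COC(=C=O)/C(C)=C(/O)C#CC(=C)[C@H](CC=C(C)C)OC(=O)/C(C)=C/C | intermediate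
25 | 4-hydroxy-2-methoxy-3-methyl-6-[(3S)-6-methyl-3-{[(2E)-2-methylbut-2-enoyl]oxy}hepta-1,5-dien-2-yl]phenoxyl-5-yl diradical (O-centred radical at C1, σ-radical at C5) | COc1c([O])c(C(=C)[C@H](CC=C(C)C)OC(=O)/C(C)=C/C)[c]c(O)c1C | intermediate
26 | (3S)-2-(5-methoxy-4-methyl-3,6-dioxocyclohexa-1,4-dien-1-yl)-6-methylhepta-1,5-dien-3-yl (2E)-2-methylbut-2-enoate | C=C(C1=CC(=O)C(C)=C(OC)C1=O)[C@H](CC=C(C)C)OC(=O)/C(C)=C/C | target

## Step count and risks

Total steps: 9. Longest linear sequence: 9 steps (from 1; all other inputs are bought).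

The three steps most likely to fail:

Step 3. Single acylation of an ester by an acetylide can over-add or stall. The fallback sets out from 5. MeNHOMe·HCl and iPrMgCl (THF, −20 °C) convert the ester into the Weinreb amide (2S)-N-methoxy-N,5-dimethyl-2-[(triethylsilyl)oxy]hex-4-enamide F1. F1 takes up exactly one equivalent of 7 (THF, −78 → 0 °C) through a chelated tetrahedral intermediate and gives the ynone on work-up, so the fallback comes back to the route at 8.

Step 4. The Zn/CH2Br2/TiCl4 methylenation of a hindered, conjugated α-silyloxy ynone may be slow or may reduce the ynone. The fallback sets out from 8. Me3SiCH2MgCl with CeCl3 (THF, −78 °C) adds 1,2 to the ketone and gives the β-hydroxysilane (4S)-7-methyl-4-[(triethylsilyl)oxy]-1-(trimethylsilyl)-3-[(trimethylsilyl)methyl]oct-6-en-1-yn-3-ol F2 as both C3 epimers. Peterson elimination with KH (THF, 0 °C) then gives the enyne, so the fallback comes back to the route at 11.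

Step 9. The key thermolysis is run with the allylic tiglate in place and the product is a heat-sensitive vinylquinone. The fallback sets out from 21. The diol is thermolysed directly (toluene, 110 °C) to the hydroxy quinone 5-[(3S)-3-hydroxy-6-methylhepta-1,5-dien-2-yl]-3-methoxy-2-methylcyclohexa-2,5-diene-1,4-dione F3. F3 is then acylated with 22 (pyridine, CH2Cl2, 0 °C), so the fallback comes back to the route at 26. This keeps the ester out of the thermal step, and the acylation no longer has to distinguish two hydroxyl groups.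

## Further compounds

F1 | step 3 | (2S)-N-methoxy-N,5-dimethyl-2-[(triethylsilyl)oxy]hex-4-enamide | CON(C)C(=O)[C@@H](O[Si](CC)(CC)CC)CC=C(C)C
F2 | step 4 | (4S)-7-methyl-4-[(triethylsilyl)oxy]-1-(trimethylsilyl)-3-[(trimethylsilyl)methyl]oct-6-en-1-yn-3-ol | C[Si](C)(C)C#CC(O)(C[Si](C)(C)C)[C@@H](O[Si](CC)(CC)CC)CC=C(C)C
F3 | step 9 | 5-[(3S)-3-hydroxy-6-methylhepta-1,5-dien-2-yl]-3-methoxy-2-methylcyclohexa-2,5-diene-1,4-dione | C=C(C1=CC(=O)C(C)=C(OC)C1=O)[C@@H](O)CC=C(C)C
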